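**Retrosynthetic overview**
1. The target acid comes from its allyl ester carrying a silyloxy group at C2 (indene numbering), by desilylation, oxidation and Pd-catalysed deallylation.
2. That bicycle comes from an all-E acyclic tetraene (styryl diene, 2-ethyl enoate, three-atom tether) by one intramolecular Diels–Alder reaction. It forms the C4–C5 and C3a–C7a bonds, so the cyclohexene and the five-membered ring close in the same event; there is no ring before it.
3. The tetraene comes from a five-carbon stereotriad by E-selective Wittig and Horner–Wadsworth–Emmons olefinations, first toward the styryl triene, then toward the enoate.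
4. The stereotriad comes from an Evans syn-aldol between a butanoyl oxazolidinone and an α-chiral aldehyde; this intermolecular aldol makes the C1–C2 bond and joins the two chiral fragments.
5. The α-chiral aldehyde comes from the same butanoyl oxazolidinone by an asymmetric formaldehyde aldol.

Assumption: ring atoms are named by the indene numbering of the target (ketone at C2, ring fusion C3a/C7a, acid at C4, styryl at C5, alkene C6=C7); bases, oxidants, silylating agents and PPh3 carry no compound number.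

**Route**

Step 1
Reactants: 1 (R)-4-benzyloxazolidin-2-one; 2 butanoyl chloride
Product: 4 (R)-4-benzyl-3-butanoyloxazolidin-2-one, via lithium amide 3 (not isolated)
Conditions: n-BuLi (1.0 equiv), THF, −78 °C; then 2, −78 to 0 °C
Reagents that add atoms: none
Why: N-acylation of the lithiated oxazolidinone by the acid chloride (nucleophilic acyl substitution) is clean and touches no stereocenter.

Step 2
Reactants: 4 (R)-4-benzyl-3-butanoyloxazolidin-2-one
Product: 6 (R)-4-benzyl-3-[(2S)-2-(hydroxymethyl)butanoyl]oxazolidin-2-one, via titanium enolate 5 (not isolated)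
Conditions: TiCl4 (1.05 equiv), i-Pr2NEt (1.1 equiv), CH2Cl2, 0 °C; then 1,3,5-trioxane (1.1 equiv), TiCl4 (1.05 equiv), 0 °C; aq. NH4Cl
Reagents that add atoms: 1,3,5-trioxane, C1OCOCO1
Why: Evans titanium-enolate aldol with formaldehyde (hydroxymethylation); the chelated (Z)-enolate is attacked on the face away from the benzyl group, which sets the (S) center (future C3).

Step 3
Reactants: 6 hydroxymethyl imide
Product: 7 (R)-4-benzyl-3-[(2S)-2-{[(tert-butyldimethylsilyl)oxy]methyl}butanoyl]oxazolidin-2-one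
Conditions: TBSCl, imidazole, DMF, rt
Reagents that add atoms: tert-butyldimethylsilyl chloride, CC(C)(C)[Si](C)(C)Cl
Why: Standard silylation of a primary alcohol under mild base that does not epimerize the α-center.

Step 4
Reactants: 7 silyl ether imide
Product: 8 (2R)-2-{[(tert-butyldimethylsilyl)oxy]methyl}butan-1-ol
Conditions: LiBH4 (2 equiv), MeOH (2 equiv), Et2O, 0 °C
Reagents that add atoms: none
Why: Reductive cleavage of the exocyclic imide carbonyl by borohydride frees the auxiliary for reuse and leaves the stereocenter untouched (the descriptor changes only through CIP priorities).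

Step 5
Reactants: 8 mono-silylated diol
Product: 9 (2S)-2-{[(tert-butyldimethylsilyl)oxy]methyl}butanal
Conditions: Dess–Martin periodinane, CH2Cl2, 0 °C to rt; used crude at once
Reagents that add atoms: none
Why: Dess–Martin oxidation is near neutral, so the α-stereocenter of the aldehyde is not epimerized.

Step 6
Reactants: 4 (R)-4-benzyl-3-butanoyloxazolidin-2-one; 9 α-chiral aldehyde
Product: 11 (R)-4-benzyl-3-[(2R,3S,4S)-5-[(tert-butyldimethylsilyl)oxy]-2,4-diethyl-3-hydroxypentanoyl]oxazolidin-2-one, via boron enolate 10 (not isolated)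
Conditions: n-Bu2BOTf (1.1 equiv), i-Pr2NEt (1.2 equiv), CH2Cl2, −78 to 0 °C; then 9, −78 to 0 °C; pH 7 buffer, MeOH, 30% H2O2, 0 °C
Reagents that add atoms: none
Why: Evans syn-aldol through the (Z)-dibutylboron enolate and a closed Zimmerman–Traxler transition state; the auxiliary sets the (2R,3S) centers (future C1 and the C2 carbinol), and the (S) center of 9 places the new hydroxyl anti to its ethyl group.

Step 7
Reactants: 11 aldol adduct
Product: 12 (R)-4-benzyl-3-[(2R,3S,4S)-3,5-bis[(tert-butyldimethylsilyl)oxy]-2,4-diethylpentanoyl]oxazolidin-2-one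
Conditions: TBSOTf, 2,6-lutidine, CH2Cl2, −78 to 0 °C
Reagents that add atoms: tert-butyldimethylsilyl triflate, CC(C)(C)[Si](C)(C)OS(=O)(=O)C(F)(F)F
Why: The silyl triflate silylates the hindered secondary alcohol and blocks retro-aldol in the later steps.

Step 8
Reactants: 12 bis-silyl imide
Product: 13 (2S,3R,4S)-3,5-bis[(tert-butyldimethylsilyl)oxy]-2,4-diethylpentan-1-ol
Conditions: LiBH4 (3 equiv), MeOH (3 equiv), THF, 0 °C to rt
Reagents that add atoms: none
Why: Reductive removal of the auxiliary by borohydride gives the primary alcohol without touching the three stereocenters or the silyl ethers.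

Step 9
Reactants: 13 primary alcohol
Product: 14 (2R,3S,4S)-3,5-bis[(tert-butyldimethylsilyl)oxy]-2,4-diethylpentanal
Conditions: Dess–Martin periodinane, CH2Cl2, 0 °C to rt
Reagents that add atoms: none
Why: Mild Dess–Martin oxidation gives the α-chiral β-silyloxy aldehyde without epimerization or β-elimination.

Step 10
Reactants: 15 2-bromobutanoyl bromide (racemic); 16 allyl alcohol
Product: 17 allyl 2-bromobutanoate (racemic)
Conditions: pyridine, CH2Cl2, 0 °C to rt
Reagents that add atoms: none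
Why: Simple acylation of the alcohol by the acid bromide.

Step 11
Reactants: 17 allyl 2-bromobutanoate
Product: 19 allyl 2-(triphenylphosphoranylidene)butanoate, via phosphonium bromide 18 (not isolated)
Conditions: PPh3, toluene, 90 °C; then 1 M NaOH, CH2Cl2, 0 °C
Reagents that add atoms: triphenylphosphine, c1ccc(cc1)P(c1ccccc1)c1ccccc1
Why: SN2 quaternization of the phosphine followed by deprotonation gives the stabilized ylide used for all three Wittig reactions.

Step 12
Reactants: 14 stereotriad aldehyde; 19 stabilized ylide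
Product: 20 allyl (2E,4S,5R,6S)-5,7-bis[(tert-butyldimethylsilyl)oxy]-2,4,6-triethylhept-2-enoate
Conditions: toluene, 90 °C
Reagents that add atoms: none
Why: Wittig olefination with an α-substituted stabilized ylide gives the (E)-trisubstituted enoate under neutral conditions that spare the α-stereocenter.

Step 13
Reactants: 20 enoate
Product: 21 (2E,4S,5R,6S)-5,7-bis[(tert-butyldimethylsilyl)oxy]-2,4,6-triethylhept-2-en-1-ol
Conditions: i-Bu2AlH (2.5 equiv), CH2Cl2, −78 °C
Reagents that add atoms: none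
Why: 1,2-Reduction of the conjugated ester by the aluminium hydride gives the allylic alcohol with the alkene geometry intact.

Step 14
Reactants: 21 allylic alcohol
Product: 22 (2E,4S,5R,6S)-5,7-bis[(tert-butyldimethylsilyl)oxy]-2,4,6-triethylhept-2-enal
Conditions: MnO2 (excess), CH2Cl2, rt
Reagents that add atoms: none
Why: MnO2 oxidizes allylic alcohols chemoselectively and does not isomerize the (E)-alkene.

Step 15
Reactants: 22 enal; 19 stabilized ylide
Product: 23 allyl (2E,4E,6S,7R,8S)-7,9-bis[(tert-butyldimethylsilyl)oxy]-2,4,6,8-tetraethylnona-2,4-dienoate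
Conditions: toluene, 100 °C
Reagents that add atoms: none
Why: A second Wittig olefination with the stabilized ylide adds the next (E)-trisubstituted alkene, with the ester carbon trans to the chain as the diene later requires.

Step 16
Reactants: 23 dienoate
Product: 24 (2E,4E,6S,7R,8S)-7,9-bis[(tert-butyldimethylsilyl)oxy]-2,4,6,8-tetraethylnona-2,4-dien-1-ol
Conditions: i-Bu2AlH (2.5 equiv), CH2Cl2, −78 °C
Reagents that add atoms: none
Why: 1,2-Reduction of the dienoate by the aluminium hydride gives the dienol.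

Step 17
Reactants: 24 dienol
Product: 25 (2E,4E,6S,7R,8S)-7,9-bis[(tert-butyldimethylsilyl)oxy]-2,4,6,8-tetraethylnona-2,4-dienal
Conditions: MnO2 (excess), CH2Cl2, rt
Reagents that add atoms: none
Why: Chemoselective allylic oxidation by MnO2 gives the dienal without touching the silyl ethers.

Step 18
Reactants: 25 dienal; 26 diethyl benzylphosphonate
Product: 28 (1E,3E,5E,7S,8R,9S)-8,10-bis[(tert-butyldimethylsilyl)oxy]-3,5,7,9-tetraethyl-1-phenyldeca-1,3,5-triene, via sodium phosphonate carbanion 27 (not isolated)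
Conditions: 26 (1.2 equiv), NaN(SiMe3)2 (1.1 equiv), THF, −78 °C; then 25, −78 °C to rt
Reagents that add atoms: none
Why: Horner–Wadsworth–Emmons olefination with a benzylphosphonate gives the (E)-styryl alkene, and preforming the carbanion keeps free base away from the dienal.

Step 19
Reactants: 28 bis-silyl triene
Product: 29 (2S,3R,4S,5E,7E,9E)-3-[(tert-butyldimethylsilyl)oxy]-2,4,6,8-tetraethyl-10-phenyldeca-5,7,9-trien-1-ol
Conditions: HF·pyridine, pyridine, THF, 0 °C to rt
Reagents that add atoms: none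
Why: Buffered fluoride desilylation removes the unhindered primary silyl ether far faster than the secondary one flanked by two branched carbons.

Step 20
Reactants: 29 primary alcohol
Product: 30 (2R,3R,4S,5E,7E,9E)-3-[(tert-butyldimethylsilyl)oxy]-2,4,6,8-tetraethyl-10-phenyldeca-5,7,9-trienal
Conditions: Dess–Martin periodinane, pyridine, CH2Cl2, 0 °C
Reagents that add atoms: none
Why: Buffered Dess–Martin oxidation gives the α-chiral aldehyde without epimerization and leaves the triene alone.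

Step 21
Reactants: 30 triene aldehyde; 19 stabilized ylide
Product: 32 allyl (1S,2R,3S,3aR,4R,5S,7aR)-2-[(tert-butyldimethylsilyl)oxy]-1,3,4,5,7-pentaethyl-5-[(E)-2-phenylethenyl]-2,3,3a,4,5,7a-hexahydro-1H-indene-4-carboxylate, via acyclic tetraene 31 (not isolated)
Conditions: toluene (0.01 M), BHT (cat.), 80 °C until 30 is consumed; then 110 °C
Reagents that add atoms: none
Why: Wittig olefination gives the (E)-enoate and the tetraene then undergoes an intramolecular Diels–Alder reaction in which 1,3-allylic strain at both ethyl-bearing allylic stereocenters fixes the reacting faces, giving the trans ring fusion (C3a, C7a), while the E geometries of enoate and diene fix the quaternary centers C4 and C5.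

Step 22
Reactants: 32 silyl ether cycloadduct
Product: 33 allyl (1S,2R,3S,3aR,4R,5S,7aR)-1,3,4,5,7-pentaethyl-2-hydroxy-5-[(E)-2-phenylethenyl]-2,3,3a,4,5,7a-hexahydro-1H-indene-4-carboxylate
Conditions: HF·pyridine (excess), THF, rt to 40 °C
Reagents that add atoms: none
Why: Unbuffered fluoride desilylation cleaves the hindered secondary silyl ether, and the neopentyl-type allyl ester and the alkenes are inert to it.

Step 23
Reactants: 33 cyclopentanol
Product: 34 allyl (1S,3S,3aR,4R,5S,7aR)-1,3,4,5,7-pentaethyl-2-oxo-5-[(E)-2-phenylethenyl]-2,3,3a,4,5,7a-hexahydro-1H-indene-4-carboxylate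
Conditions: Dess–Martin periodinane, pyridine, CH2Cl2, 0 °C to rt
Reagents that add atoms: none
Why: Dess–Martin oxidation gives the cyclopentanone under non-enolizing conditions, so C1 and C3 (each ethyl trans to its ring neighbour) keep their configuration.

Step 24
Reactants: 34 allyl ester
Product: 35 (1S,3S,3aR,4R,5S,7aR)-1,3,4,5,7-pentaethyl-2-oxo-5-[(E)-2-phenylethenyl]-2,3,3a,4,5,7a-hexahydro-1H-indene-4-carboxylic acid
Conditions: Pd(PPh3)4 (5 mol %), morpholine (10 equiv), THF, rt; dilute citric acid work-up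
Reagents that add atoms: none
Why: Tsuji–Trost deallylation ionizes the allyl–oxygen bond, so the acid is freed without attack at the very hindered carbonyl and without acid or base that could lactonize or epimerize.

**Compound list**

1 | (R)-4-benzyloxazolidin-2-one | O=C1N[C@H](Cc2ccccc2)CO1 | starting material
2 | butanoyl chloride | CCCC(=O)Cl | starting material
3 | N-lithio-(R)-4-benzyloxazolidin-2-one (lithium amide of 1) | [Li]N1[C@H](Cc2ccccc2)COC1=O | intermediate
4 | (R)-4-benzyl-3-butanoyloxazolidin-2-one | CCCC(=O)N1[C@H](Cc2ccccc2)COC1=O | intermediate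
5 | trichlorotitanium (Z)-enolate of 4 | CC/C=C(\O[Ti](Cl)(Cl)Cl)N1[C@H](Cc2ccccc2)COC1=O | intermediate
6 | (R)-4-benzyl-3-[(2S)-2-(hydroxymethyl)butanoyl]oxazolidin-2-one | CC[C@@H](CO)C(=O)N1[C@H](Cc2ccccc2)COC1=O | intermediate
7 | (R)-4-benzyl-3-[(2S)-2-{[(tert-butyldimethylsilyl)oxy]methyl}butanoyl]oxazolidin-2-one | CC[C@@H](CO[Si](C)(C)C(C)(C)C)C(=O)N1[C@H](Cc2ccccc2)COC1=O | intermediate
8 | (2R)-2-{[(tert-butyldimethylsilyl)oxy]methyl}butan-1-ol | CC[C@@H](CO[Si](C)(C)C(C)(C)C)CO | intermediate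
9 | (2S)-2-{[(tert-butyldimethylsilyl)oxy]methyl}butanal | CC[C@@H](CO[Si](C)(C)C(C)(C)C)C=O | intermediate
10 | di-n-butylboron (Z)-enolate of 4 | CC/C=C(\OB(CCCC)CCCC)N1[C@H](Cc2ccccc2)COC1=O | intermediate
11 | (R)-4-benzyl-3-[(2R,3S,4S)-5-[(tert-butyldimethylsilyl)oxy]-2,4-diethyl-3-hydroxypentanoyl]oxazolidin-2-one | CC[C@@H](C(=O)N1[C@H](Cc2ccccc2)COC1=O)[C@@H](O)[C@@H](CC)CO[Si](C)(C)C(C)(C)C | intermediate
12 | (R)-4-benzyl-3-[(2R,3S,4S)-3,5-bis[(tert-butyldimethylsilyl)oxy]-2,4-diethylpentanoyl]oxazolidin-2-one | CC[C@@H](C(=O)N1[C@H](Cc2ccccc2)COC1=O)[C@@H](O[Si](C)(C)C(C)(C)C)[C@@H](CC)CO[Si](C)(C)C(C)(C)C | intermediate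
13 | (2S,3R,4S)-3,5-bis[(tert-butyldimethylsilyl)oxy]-2,4-diethylpentan-1-ol | CC[C@@H](CO)[C@@H](O[Si](C)(C)C(C)(C)C)[C@@H](CC)CO[Si](C)(C)C(C)(C)C | intermediate
14 | (2R,3S,4S)-3,5-bis[(tert-butyldimethylsilyl)oxy]-2,4-diethylpentanal | CC[C@@H](C=O)[C@@H](O[Si](C)(C)C(C)(C)C)[C@@H](CC)CO[Si](C)(C)C(C)(C)C | intermediate
15 | 2-bromobutanoyl bromide (racemic) | CCC(Br)C(Br)=O | starting material
16 | allyl alcohol (prop-2-en-1-ol) | C=CCO | starting material
17 | allyl 2-bromobutanoate (racemic) | CCC(Br)C(=O)OCC=C | intermediate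
18 | [1-(allyloxycarbonyl)propyl]triphenylphosphonium bromide (racemic) | CCC(C(=O)OCC=C)[P+](c1ccccc1)(c1ccccc1)c1ccccc1.[Br-] | intermediate
19 | allyl 2-(triphenylphosphoranylidene)butanoate | CCC(C(=O)OCC=C)=P(c1ccccc1)(c1ccccc1)c1ccccc1 | intermediate
20 | allyl (2E,4S,5R,6S)-5,7-bis[(tert-butyldimethylsilyl)oxy]-2,4,6-triethylhept-2-enoate | C=CCOC(=O)/C(CC)=C/[C@H](CC)[C@@H](O[Si](C)(C)C(C)(C)C)[C@@H](CC)CO[Si](C)(C)C(C)(C)C | intermediate
21 | (2E,4S,5R,6S)-5,7-bis[(tert-butyldimethylsilyl)oxy]-2,4,6-triethylhept-2-en-1-ol | OC/C(CC)=C/[C@H](CC)[C@@H](O[Si](C)(C)C(C)(C)C)[C@@H](CC)CO[Si](C)(C)C(C)(C)C | intermediate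
22 | (2E,4S,5R,6S)-5,7-bis[(tert-butyldimethylsilyl)oxy]-2,4,6-triethylhept-2-enal | O=C/C(CC)=C/[C@H](CC)[C@@H](O[Si](C)(C)C(C)(C)C)[C@@H](CC)CO[Si](C)(C)C(C)(C)C | intermediate
23 | allyl (2E,4E,6S,7R,8S)-7,9-bis[(tert-butyldimethylsilyl)oxy]-2,4,6,8-tetraethylnona-2,4-dienoate | C=CCOC(=O)/C(CC)=C/C(CC)=C/[C@H](CC)[C@@H](O[Si](C)(C)C(C)(C)C)[C@@H](CC)CO[Si](C)(C)C(C)(C)C | intermediate
24 | (2E,4E,6S,7R,8S)-7,9-bis[(tert-butyldimethylsilyl)oxy]-2,4,6,8-tetraethylnona-2,4-dien-1-ol | OC/C(CC)=C/C(CC)=C/[C@H](CC)[C@@H](O[Si](C)(C)C(C)(C)C)[C@@H](CC)CO[Si](C)(C)C(C)(C)C | intermediate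
25 | (2E,4E,6S,7R,8S)-7,9-bis[(tert-butyldimethylsilyl)oxy]-2,4,6,8-tetraethylnona-2,4-dienal | O=C/C(CC)=C/C(CC)=C/[C@H](CC)[C@@H](O[Si](C)(C)C(C)(C)C)[C@@H](CC)CO[Si](C)(C)C(C)(C)C | intermediate
26 | diethyl benzylphosphonate | CCOP(=O)(Cc1ccccc1)OCC | starting material
27 | sodium (diethoxyphosphoryl)(phenyl)methanide | [Na+].[CH-](c1ccccc1)P(=O)(OCC)OCC | intermediate
28 | (1E,3E,5E,7S,8R,9S)-8,10-bis[(tert-butyldimethylsilyl)oxy]-3,5,7,9-tetraethyl-1-phenyldeca-1,3,5-triene | c1ccccc1/C=C/C(CC)=C/C(CC)=C/[C@H](CC)[C@@H](O[Si](C)(C)C(C)(C)C)[C@@H](CC)CO[Si](C)(C)C(C)(C)C | intermediate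
29 | (2S,3R,4S,5E,7E,9E)-3-[(tert-butyldimethylsilyl)oxy]-2,4,6,8-tetraethyl-10-phenyldeca-5,7,9-trien-1-ol | c1ccccc1/C=C/C(CC)=C/C(CC)=C/[C@H](CC)[C@@H](O[Si](C)(C)C(C)(C)C)[C@@H](CC)CO | intermediate
30 | (2R,3R,4S,5E,7E,9E)-3-[(tert-butyldimethylsilyl)oxy]-2,4,6,8-tetraethyl-10-phenyldeca-5,7,9-trienal | c1ccccc1/C=C/C(CC)=C/C(CC)=C/[C@H](CC)[C@@H](O[Si](C)(C)C(C)(C)C)[C@@H](CC)C=O | intermediate
31 | allyl (2E,4S,5R,6S,7E,9E,11E)-5-[(tert-butyldimethylsilyl)oxy]-2,4,6,8,10-pentaethyl-12-phenyldodeca-2,7,9,11-tetraenoate | c1ccccc1/C=C/C(CC)=C/C(CC)=C/[C@H](CC)[C@@H](O[Si](C)(C)C(C)(C)C)[C@@H](CC)/C=C(CC)/C(=O)OCC=C | intermediate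
32 | allyl (1S,2R,3S,3aR,4R,5S,7aR)-2-[(tert-butyldimethylsilyl)oxy]-1,3,4,5,7-pentaethyl-5-[(E)-2-phenylethenyl]-2,3,3a,4,5,7a-hexahydro-1H-indene-4-carboxylate | CCC1=C[C@@](/C=C/c2ccccc2)(CC)[C@](CC)(C(=O)OCC=C)[C@@H]2[C@@H]1[C@H](CC)[C@@H](O[Si](C)(C)C(C)(C)C)[C@H]2CC | intermediate
33 | allyl (1S,2R,3S,3aR,4R,5S,7aR)-1,3,4,5,7-pentaethyl-2-hydroxy-5-[(E)-2-phenylethenyl]-2,3,3a,4,5,7a-hexahydro-1H-indene-4-carboxylate | CCC1=C[C@@](/C=C/c2ccccc2)(CC)[C@](CC)(C(=O)OCC=C)[C@@H]2[C@@H]1[C@H](CC)[C@@H](O)[C@H]2CC | intermediate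
34 | allyl (1S,3S,3aR,4R,5S,7aR)-1,3,4,5,7-pentaethyl-2-oxo-5-[(E)-2-phenylethenyl]-2,3,3a,4,5,7a-hexahydro-1H-indene-4-carboxylate | CCC1=C[C@@](/C=C/c2ccccc2)(CC)[C@](CC)(C(=O)OCC=C)[C@@H]2[C@@H]1[C@H](CC)C(=O)[C@H]2CC | intermediate
35 | (1S,3S,3aR,4R,5S,7aR)-1,3,4,5,7-pentaethyl-2-oxo-5-[(E)-2-phenylethenyl]-2,3,3a,4,5,7a-hexahydro-1H-indene-4-carboxylic acid | CCC1=C[C@@](/C=C/c2ccccc2)(CC)[C@](CC)(C(=O)O)[C@@H]2[C@@H]1[C@H](CC)C(=O)[C@H]2CC | target

**Step count**

Total: 24 steps. Longest linear sequence: 22 steps (steps 1–9 and 12–24, from 1); steps 10–11 are the ylide side branch.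

**Three steps most likely to fail, with fallbacks**

Step 21 (Wittig/Diels–Alder cascade). The cycloaddition must form two adjacent quaternary carbons with a diene that carries an inward ethyl group, and a [1,5]-hydrogen shift in that diene can compete at 110 °C. The fallback sets out from 30 and comes back at 34. The Wittig reaction of 30 with 19 is run in CH2Cl2 at 40 °C, where no cycloaddition occurs, and tetraene 31 is isolated. HF·pyridine in THF then removes the silyl group to give the hydroxy tetraene F1. Dess–Martin periodinane with pyridine at 0 °C oxidizes it to the keto tetraene F2. With the tether carbon now planar, F2 is expected to cyclize at a lower temperature (25–60 °C in toluene) under the same allylic-strain control and gives 34 directly, so steps 22 and 23 fall away.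

Step 8 (borohydride cleavage of the hindered imide 12). The α-ethyl, β-silyloxy imide may react slowly or open the oxazolidinone ring instead. The fallback sets out from 11 and comes back at 14. Transamidation of 11 with AlMe3 and MeNH(OMe)·HCl (THF, −20 to 0 °C), assisted by the free hydroxyl, gives the Weinreb amide F3. TBSOTf and 2,6-lutidine convert it into the silylated Weinreb amide F4. Reduction with i-Bu2AlH (THF, −78 °C) gives aldehyde 14 directly, so 12 and 13 are bypassed.

Step 18 (Horner–Wadsworth–Emmons reaction on dienal 25). The strongly basic phosphonate carbanion may remove the ε-hydrogen at the allylic stereocenter (epimerization or deconjugation) or give E/Z mixtures. The fallback sets out from 25 and comes back at 28. Takai olefination of 25 (CHI3, CrCl2, THF, 0 °C) under non-basic conditions gives the (E)-iodotriene F5. Suzuki coupling of F5 with phenylboronic acid (Pd(PPh3)4, K3PO4, THF/H2O, 50 °C) gives 28 with retention of alkene geometry.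

**Further compounds**

F1 | step 21 | allyl (2E,4S,5R,6S,7E,9E,11E)-2,4,6,8,10-pentaethyl-5-hydroxy-12-phenyldodeca-2,7,9,11-tetraenoate | c1ccccc1/C=C/C(CC)=C/C(CC)=C/[C@H](CC)[C@@H](O)[C@@H](CC)/C=C(CC)/C(=O)OCC=C
F2 | step 21 | allyl (2E,4S,6S,7E,9E,11E)-2,4,6,8,10-pentaethyl-5-oxo-12-phenyldodeca-2,7,9,11-tetraenoate | c1ccccc1/C=C/C(CC)=C/C(CC)=C/[C@H](CC)C(=O)[C@@H](CC)/C=C(CC)/C(=O)OCC=C
F3 | step 8 | (2R,3S,4S)-5-[(tert-butyldimethylsilyl)oxy]-2,4-diethyl-3-hydroxy-N-methoxy-N-methylpentanamide | CC[C@@H](C(=O)N(C)OC)[C@@H](O)[C@@H](CC)CO[Si](C)(C)C(C)(C)C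
F4 | step 8 | (2R,3S,4S)-3,5-bis[(tert-butyldimethylsilyl)oxy]-2,4-diethyl-N-methoxy-N-methylpentanamide | CC[C@@H](C(=O)N(C)OC)[C@@H](O[Si](C)(C)C(C)(C)C)[C@@H](CC)CO[Si](C)(C)C(C)(C)C
F5 | step 18 | (1E,3E,5E,7S,8R,9S)-8,10-bis[(tert-butyldimethylsilyl)oxy]-3,5,7,9-tetraethyl-1-iododeca-1,3,5-triene | I/C=C/C(CC)=C/C(CC)=C/[C@H](CC)[C@@H](O[Si](C)(C)C(C)(C)C)[C@@H](CC)CO[Si](C)(C)C(C)(C)C
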